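A fixed amount of catalyst cannot turn over faster while both its reactants fall, yet the grey run goes from 13.4 mM min⁻¹ up to its first reading to 16.5 mM min⁻¹ between its second and third. So you need two routes, and you solve each at its own end.

| flask | substrate | coupling partner | free catalyst | time |
|---|---|---|---|---|
| ochre | 100 mM | 120 mM | 1.00 mM |  |
| amber | 40.0 mM | 60.0 mM | 1.00 mM |  |
| grey | 300 mM | 120 mM | 1.00 mM |  |
| teal | 100 mM | 240 mM | 1.00 mM |  |
| red | 500 mM | 600 mM | 1.00 mM | 12 min |

| ochre run: time / min | ochre run: [target] / mM | amber run: time / min | amber run: [target] / mM | grey run: time / min | grey run: [target] / mM | teal run: time / min | teal run: [target] / mM |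
|---|---|---|---|---|---|---|---|
| 1.7 | 12.0 | 1.7 | 4.9 | 1.7 | 22.7 | 1.7 | 17.4 |
| 3.4 | 24.5 | 3.4 | 9.7 | 3.4 | 55.5 | 3.4 | 40.2 |
| 5.1 | 36.8 | 5.1 | 13.3 | 5.1 | 83.5 | 5.1 | 61.5 |
| 6.9 | 49.3 | 6.9 | 17.6 | 6.9 | 99.9 | 6.9 | 75.9 |
| 8.6 | 57.6 | 8.6 | 20.6 | 8.6 | 106.5 | 8.6 | 83.8 |
| 10 | 64.6 | 10 | 23.3 | 10 | 108.4 | 10 | 86.8 |
| 12 | 70.3 | 12 | 25.2 | 12 | 108.0 | 12 | 88.8 |

(standard deviation of a reading: 0.5 mM)

- the exponent of [substrate] in the starting rate at the charge of the ochre run (at the point where two percent of the substrate have become target) (one fixed amount of target, the same in the runs compared)
- the exponent of [coupling partner] in the starting rate at the charge of the ochre run (at the point where two percent of the substrate have become target)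
- target in the red run at 12 min, as a share of the substrate charged

- Overall: substrate + coupling partner -> target, with free catalyst as catalyst.
- Constant volume, constant temperature.
- The analysis sees a species whether free or bound.
- "The second partner" is coupling partner.
- An order is taken over about fifteen percent of the charge, up and down.

Take the low end first, with a bench rule: the catalyst route goes as the square root of c(substrate) times c(coupling partner). That is an exponent of 0.5 for each, and I commit to it for both orders. The amber run tests it. Its first reading over the ochre first reading, at the same time, is 0.408, and the square root of the charge ratio gives 0.447. The first ochre reading, taken as a mean rate from the start, sets the factor in front at 0.0644 min⁻¹.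

The border shows in the teal run. Midway between its first two readings, at 28.8 mM of target, c(substrate) is 71.2 mM and c(coupling partner) is 211 mM. The rule allows 7.90 mM min⁻¹ there, but the readings give 13.4 mM min⁻¹. I give the excess to a second route, fed by target, with a rate proportional to c(substrate), c(coupling partner) and c(target). Scaling that excess gives 41.3 mM for the teal run: the handover amount, the target at which the target-fed route matches the catalyst route. It goes inversely as the square root of c(substrate) times c(coupling partner).

For the red run that gives 9.25 mM, far below its substrate charge. The catalyst route, at 35.3 mM min⁻¹, reaches that amount in 0.262 min, and the same span is then the e-folding time of target. Target reaches the size of the charge about 1.05 min later. Near the end the excess of coupling partner is small, so the span stretches to 1.57 min, yet 12 min still holds 7.64 of those. Substrate is the limiting reagent in the red run, so I expect it to turn over well before 12 min. For the level I take a reading: the grey run stands flat at 90.0% of its coupling partner charge. I reckon 90.0% for the red run.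

The forecast, noting that “Grey and teal then speed up”, gave exponents of 0.55 and 0.45 and 62% for the red run, with a range of 45% to 80%. The simulation gives 0.47, 0.50 and 88.7%.

    free catalyst + substrate → catalyst-substrate complex (152.4 L mol⁻¹ min⁻¹)
    catalyst-substrate complex + coupling partner → loaded catalyst (115.8 L mol⁻¹ min⁻¹)
    loaded catalyst → target + free catalyst (52.50 min⁻¹)
    target → decomposed product (0.01122 min⁻¹)
    substrate + coupling partner + target → 2 target (17.16 L² mol⁻² min⁻¹)

For the amber run my estimate of the handover amount, 103 mM, stands above the substrate charge, and that run took 3.64 min to make 10.0 mM of target and 4.69 min for the next 10.0 mM. In the red run free catalyst made target through catalyst-substrate complex and loaded catalyst, and the step with 17.2 L² mol⁻² min⁻¹ ran beside it, both routes on either side of my estimated handover amount of 9.25 mM, which is 1.85% of the substrate charged. Target meanwhile went to decomposed product at 0.0112 min⁻¹, and at 12 min target stood at 88.7% of the substrate charged.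

The runs were computed for substances that don't exist; the scatter is artificial.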